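**Retrosynthetic overview**
- The plan rests on pyranone ring C of flavone 24. Its C4 sits between C4a of phloroglucinol ring A, which is flanked by two equivalent oxygens (the future O1 and 5‑O), and C3, while C2 carries ring B. C4 is therefore taken as CO, C4a as the iodinated carbon of triacetate 19, and C2–C3 as the terminal alkyne of 16, so that C4a–C4, C4–C3 and O1–C2 form in one operation; methanolysis of the two remaining acetates follows.
- Alkyne 16 comes from aryl iodide 13 (Sonogashira coupling, desilylation), and 13 from allyl compound 11 by cross‑metathesis to the prenyl group.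
- Dihydrofuran ring D of 11 comes from 5‑exo opening of threo epoxy alcohol 9 by the ortho phenoxide; inversion gives C2 (S), trans to the C3 hydroxyl.
- Epoxy alcohol 9 comes from (R)‑allylic alcohol 8 by peracid epoxidation under 1,3‑allylic strain control, 8 from Sharpless kinetic resolution of rac‑7, and 7 from 5‑iodosalicylaldehyde 1 by allylation, Claisen rearrangement, silylation and isobutenyl Grignard addition.
- Ring order: rings A and B are bought as benzenes, ring D is closed in step 7 and ring C in step 13.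

Key step: step 13

Remark on the chemistry: the prenyl group is carried as an allyl group until after the peracid step, because a peracid would not distinguish two trisubstituted alkenes; diethylamine may strip part of the remaining acetates in step 13, which is harmless because step 14 removes them.

**Step 1**
Reactants: 1 2‑hydroxy‑5‑iodobenzaldehyde; 2 3‑bromoprop‑1‑ene (allyl bromide)
Product: 3 5‑iodo‑2‑(prop‑2‑enyloxy)benzaldehyde
Conditions: K2CO3, DMF, rt
Reagents that add atoms: none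
Why: Williamson ether synthesis, an SN2 reaction of the phenoxide with the allylic bromide that leaves the aldehyde and the aryl iodide untouched.

**Step 2**
Reactants: 3 5‑iodo‑2‑(prop‑2‑enyloxy)benzaldehyde
Product: 4 2‑hydroxy‑5‑iodo‑3‑(prop‑2‑enyl)benzaldehyde
Conditions: N,N‑diethylaniline, 190 °C, N2
Reagents that add atoms: none
Why: Aromatic Claisen rearrangement ([3,3]‑sigmatropic shift, then tautomerisation) should deliver the allyl group to C3, the only free ortho position.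

**Step 3**
Reactants: 4 2‑hydroxy‑5‑iodo‑3‑(prop‑2‑enyl)benzaldehyde
Product: 5 5‑iodo‑3‑(prop‑2‑enyl)‑2‑(triisopropylsilyloxy)benzaldehyde
Conditions: TIPSOTf, 2,6‑lutidine, CH2Cl2, 0 °C → rt
Reagents that add atoms: triisopropylsilyl trifluoromethanesulfonate, CC(C)[Si](OS(=O)(=O)C(F)(F)F)(C(C)C)C(C)C
Why: O‑silylation of the hindered phenol with a silyl triflate; the bulky silyl group should resist 1,4 oxygen‑to‑oxygen migration in the next step and is later removed by fluoride to start the cyclisation.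

**Step 4**
Reactants: 5 5‑iodo‑3‑(prop‑2‑enyl)‑2‑(triisopropylsilyloxy)benzaldehyde; 6 2‑methylprop‑1‑enylmagnesium bromide
Product: 7 rac‑1‑[5‑iodo‑3‑(prop‑2‑enyl)‑2‑(triisopropylsilyloxy)phenyl]‑3‑methylbut‑2‑en‑1‑ol
Conditions: THF, −78 → −20 °C; then sat. aq. NH4Cl
Reagents that add atoms: none
Why: Grignard 1,2‑addition to the aldehyde, with iodine–magnesium exchange by an alkenyl Grignard reagent expected to be slow at low temperature; the carbinol centre is formed racemic and is resolved in step 5.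

**Step 5**
Reactants: 7 rac‑1‑[5‑iodo‑3‑(prop‑2‑enyl)‑2‑(triisopropylsilyloxy)phenyl]‑3‑methylbut‑2‑en‑1‑ol
Product: 8 (1R)‑1‑[5‑iodo‑3‑(prop‑2‑enyl)‑2‑(triisopropylsilyloxy)phenyl]‑3‑methylbut‑2‑en‑1‑ol (recovered enantiomer, at most half of the material)
Conditions: Ti(OiPr)4, D‑(−)‑DIPT, TBHP (0.6 equiv), 4 Å MS, CH2Cl2, −20 °C, taken past half conversion
Reagents that add atoms: none
Why: Sharpless kinetic resolution, in which the titanium tartrate complex epoxidises only the allylic‑alcohol alkene and with the D‑tartrate should consume the (S)‑enantiomer as its erythro epoxide far faster (the descriptor is reversed relative to alkyl alkenyl carbinols because aryl outranks alkenyl), so the (R)‑alcohol should be recovered in high enantiomeric purity while the allyl group and the aryl iodide stay inert.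

**Step 6**
Reactants: 8 (1R)‑1‑[5‑iodo‑3‑(prop‑2‑enyl)‑2‑(triisopropylsilyloxy)phenyl]‑3‑methylbut‑2‑en‑1‑ol
Product: 9 (S)‑[(2R)‑3,3‑dimethyloxiran‑2‑yl][5‑iodo‑3‑(prop‑2‑enyl)‑2‑(triisopropylsilyloxy)phenyl]methanol (threo)
Conditions: mCPBA (1.1 equiv), NaHCO3, CH2Cl2, 0 °C
Reagents that add atoms: 3‑chloroperbenzoic acid, OOC(=O)c1cccc(Cl)c1
Why: Hydroxyl‑directed Prilezhaev epoxidation, in which 1,3‑allylic strain between the aryl group and the cis methyl group holds the carbinol hydrogen in the alkene plane so that the hydrogen‑bonded peracid attacks the face bearing the hydroxyl and sets the (2R) oxirane centre (threo) under substrate control, while the monosubstituted allyl alkene reacts far more slowly.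

**Step 7**
Reactants: 9 (S)‑[(2R)‑3,3‑dimethyloxiran‑2‑yl][5‑iodo‑3‑(prop‑2‑enyl)‑2‑(triisopropylsilyloxy)phenyl]methanol
Product: 11 (2S,3S)‑2‑(2‑hydroxypropan‑2‑yl)‑5‑iodo‑7‑(prop‑2‑enyl)‑2,3‑dihydro‑1‑benzofuran‑3‑ol, via free epoxy phenol 10 (not isolated)
Conditions: TBAF (1.2 equiv), THF, 0 °C → rt; then H2O
Reagents that add atoms: none
Why: Fluoride desilylation frees the phenoxide, which opens the epoxide at its less substituted carbon by intramolecular 5‑exo‑tet SN2 attack with inversion, so the (2R) oxirane carbon becomes C2 (S), the untouched carbinol becomes C3 (S), and the two oxygens end up trans.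

**Step 8**
Reactants: 11 (2S,3S)‑2‑(2‑hydroxypropan‑2‑yl)‑5‑iodo‑7‑(prop‑2‑enyl)‑2,3‑dihydro‑1‑benzofuran‑3‑ol; 12 2‑methylbut‑2‑ene
Product: 13 (2S,3S)‑2‑(2‑hydroxypropan‑2‑yl)‑5‑iodo‑7‑(3‑methylbut‑2‑enyl)‑2,3‑dihydro‑1‑benzofuran‑3‑ol
Conditions: second‑generation Grubbs catalyst RuCl2(=CHPh)(PCy3)(H2IMes) (5 mol %), 2‑methylbut‑2‑ene/CH2Cl2, 40 °C
Reagents that add atoms: none
Why: Olefin cross‑metathesis of the terminal allyl group with excess 2‑methylbut‑2‑ene should give the prenyl group with loss of propene, the free alcohols and the aryl iodide being tolerated by the ruthenium carbene.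

**Step 9**
Reactants: 13 (2S,3S)‑2‑(2‑hydroxypropan‑2‑yl)‑5‑iodo‑7‑(3‑methylbut‑2‑enyl)‑2,3‑dihydro‑1‑benzofuran‑3‑ol; 14 ethynyltrimethylsilane
Product: 15 (2S,3S)‑2‑(2‑hydroxypropan‑2‑yl)‑7‑(3‑methylbut‑2‑enyl)‑5‑[(trimethylsilyl)ethynyl]‑2,3‑dihydro‑1‑benzofuran‑3‑ol
Conditions: PdCl2(PPh3)2 (3 mol %), CuI (5 mol %), Et3N, THF, rt
Reagents that add atoms: none
Why: Sonogashira coupling of the aryl iodide at room temperature, which is mild enough for the benzylic carbinol and the prenyl group.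

**Step 10**
Reactants: 15 (2S,3S)‑2‑(2‑hydroxypropan‑2‑yl)‑7‑(3‑methylbut‑2‑enyl)‑5‑[(trimethylsilyl)ethynyl]‑2,3‑dihydro‑1‑benzofuran‑3‑ol
Product: 16 (2S,3S)‑5‑ethynyl‑2‑(2‑hydroxypropan‑2‑yl)‑7‑(3‑methylbut‑2‑enyl)‑2,3‑dihydro‑1‑benzofuran‑3‑ol
Conditions: K2CO3 (cat.), MeOH, rt
Reagents that add atoms: none
Why: Methoxide‑mediated protodesilylation of the alkynylsilane, under basic conditions that do not endanger the acid‑labile benzylic alcohol.

**Step 11**
Reactants: 17 benzene‑1,3,5‑triol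
Product: 18 2‑iodobenzene‑1,3,5‑triol
Conditions: I2 (1.0 equiv), NaHCO3, THF/H2O, 0 °C
Reagents that add atoms: iodine, II
Why: Electrophilic aromatic iodination of the strongly activated ring, where the threefold symmetry means that only one monoiodide can form.

**Step 12**
Reactants: 18 2‑iodobenzene‑1,3,5‑triol
Product: 19 2‑iodobenzene‑1,3,5‑triyl triacetate
Conditions: Ac2O, pyridine, DMAP (cat.), CH2Cl2, 0 °C → rt
Reagents that add atoms: acetic anhydride, CC(=O)OC(C)=O
Why: O‑acetylation by nucleophilic catalysis converts the air‑sensitive iodotriol into a stable coupling partner whose ortho acetate later serves as the masked O1 nucleophile.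

**Step 13**
Reactants: 19 2‑iodobenzene‑1,3,5‑triyl triacetate; 20 carbon monoxide; 16 (2S,3S)‑5‑ethynyl‑2‑(2‑hydroxypropan‑2‑yl)‑7‑(3‑methylbut‑2‑enyl)‑2,3‑dihydro‑1‑benzofuran‑3‑ol
Product: 23 2‑[(2S,3S)‑3‑hydroxy‑2‑(2‑hydroxypropan‑2‑yl)‑7‑(3‑methylbut‑2‑enyl)‑2,3‑dihydro‑1‑benzofuran‑5‑yl]‑4‑oxo‑4H‑chromene‑5,7‑diyl diacetate, via ynone triacetate 21 (not isolated), via diethylamino enone 22 (not isolated)
Conditions: PdCl2(PPh3)2 (5 mol %), thiourea and dppp (5 mol % each), CO (1 atm), Et2NH, 40 °C, slow addition of 16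
Reagents that add atoms: none
Why: Zerovalent palladium formed in situ from PdCl2(PPh3)2 inserts into the C–I bond of 19, CO insertion gives an aroylpalladium species, and transfer of the amine‑deprotonated alkyne followed by reductive elimination forms C4a–C4 and C4–C3 in ynone 21. Diethylamine then cleaves one of the two equivalent ortho acetates and adds to the ynone to give β‑aminoenone 22, whose phenoxide displaces the amine at C2 by conjugate addition–elimination and so forms O1–C2. The closest known reaction type is the palladium‑catalysed carbonylative annulation of ortho‑iodophenols or their acetates with terminal alkynes to give flavones. Ring C closes in the 6‑endo mode, because the enaminone directs the phenoxide to C2 and not to the 5‑exo attack that would give an aurone. No stereocentre is created, and the two on ring D are remote and stable to the mildly basic medium, as are the free alcohols and the prenyl alkene. The step needs CO insertion to outrun direct alkynylation and amine capture of the acyl complex, which the CO atmosphere, the copper‑free catalyst and slow addition of 16 should secure, while the symmetry of ring A removes any regiochemical question.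

**Step 14**
Reactants: 23 2‑[(2S,3S)‑3‑hydroxy‑2‑(2‑hydroxypropan‑2‑yl)‑7‑(3‑methylbut‑2‑enyl)‑2,3‑dihydro‑1‑benzofuran‑5‑yl]‑4‑oxo‑4H‑chromene‑5,7‑diyl diacetate
Product: 24 5,7‑dihydroxy‑2‑[(2S,3S)‑3‑hydroxy‑2‑(2‑hydroxypropan‑2‑yl)‑7‑(3‑methylbut‑2‑enyl)‑2,3‑dihydro‑1‑benzofuran‑5‑yl]‑4H‑chromen‑4‑one
Conditions: K2CO3, MeOH, 0 °C → rt; then aq. NH4Cl
Reagents that add atoms: none
Why: Base‑catalysed transesterification (methanolysis) of the two aryl acetates, under conditions that keep the benzylic carbinol from ionising or dehydrating and leave both stereocentres untouched.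

**Compound list**
1 | 2‑hydroxy‑5‑iodobenzaldehyde | O=Cc1cc(I)ccc1O | starting material
2 | 3‑bromoprop‑1‑ene | C=CCBr | starting material
3 | 5‑iodo‑2‑(prop‑2‑enyloxy)benzaldehyde | O=Cc1cc(I)ccc1OCC=C | intermediate
4 | 2‑hydroxy‑5‑iodo‑3‑(prop‑2‑enyl)benzaldehyde | O=Cc1cc(I)cc(CC=C)c1O | intermediate
5 | 5‑iodo‑3‑(prop‑2‑enyl)‑2‑(triisopropylsilyloxy)benzaldehyde | O=Cc1cc(I)cc(CC=C)c1O[Si](C(C)C)(C(C)C)C(C)C | intermediate
6 | 2‑methylprop‑1‑enylmagnesium bromide | CC(C)=C[Mg]Br | starting material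
7 | rac‑1‑[5‑iodo‑3‑(prop‑2‑enyl)‑2‑(triisopropylsilyloxy)phenyl]‑3‑methylbut‑2‑en‑1‑ol | CC(C)=CC(O)c1cc(I)cc(CC=C)c1O[Si](C(C)C)(C(C)C)C(C)C | intermediate
8 | (1R)‑1‑[5‑iodo‑3‑(prop‑2‑enyl)‑2‑(triisopropylsilyloxy)phenyl]‑3‑methylbut‑2‑en‑1‑ol | CC(C)=C[C@@H](O)c1cc(I)cc(CC=C)c1O[Si](C(C)C)(C(C)C)C(C)C | intermediate
9 | (S)‑[(2R)‑3,3‑dimethyloxiran‑2‑yl][5‑iodo‑3‑(prop‑2‑enyl)‑2‑(triisopropylsilyloxy)phenyl]methanol | CC1(C)O[C@@H]1[C@@H](O)c2cc(I)cc(CC=C)c2O[Si](C(C)C)(C(C)C)C(C)C | intermediate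
10 | 2‑[(S)‑[(2R)‑3,3‑dimethyloxiran‑2‑yl](hydroxy)methyl]‑4‑iodo‑6‑(prop‑2‑enyl)phenol (present as its phenoxide) | CC1(C)O[C@@H]1[C@@H](O)c2cc(I)cc(CC=C)c2O | intermediate (not isolated)
11 | (2S,3S)‑2‑(2‑hydroxypropan‑2‑yl)‑5‑iodo‑7‑(prop‑2‑enyl)‑2,3‑dihydro‑1‑benzofuran‑3‑ol | C=CCc1cc(I)cc2c1O[C@H](C(C)(C)O)[C@H]2O | intermediate
12 | 2‑methylbut‑2‑ene | CC=C(C)C | starting material
13 | (2S,3S)‑2‑(2‑hydroxypropan‑2‑yl)‑5‑iodo‑7‑(3‑methylbut‑2‑enyl)‑2,3‑dihydro‑1‑benzofuran‑3‑ol | CC(C)=CCc1cc(I)cc2c1O[C@H](C(C)(C)O)[C@H]2O | intermediate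
14 | ethynyltrimethylsilane | C#C[Si](C)(C)C | starting material
15 | (2S,3S)‑2‑(2‑hydroxypropan‑2‑yl)‑7‑(3‑methylbut‑2‑enyl)‑5‑[(trimethylsilyl)ethynyl]‑2,3‑dihydro‑1‑benzofuran‑3‑ol | CC(C)=CCc1cc(C#C[Si](C)(C)C)cc2c1O[C@H](C(C)(C)O)[C@H]2O | intermediate
16 | (2S,3S)‑5‑ethynyl‑2‑(2‑hydroxypropan‑2‑yl)‑7‑(3‑methylbut‑2‑enyl)‑2,3‑dihydro‑1‑benzofuran‑3‑ol | CC(C)=CCc1cc(C#C)cc2c1O[C@H](C(C)(C)O)[C@H]2O | intermediate
17 | benzene‑1,3,5‑triol | Oc1cc(O)cc(O)c1 | starting material
18 | 2‑iodobenzene‑1,3,5‑triol | Oc1cc(O)c(I)c(O)c1 | intermediate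
19 | 2‑iodobenzene‑1,3,5‑triyl triacetate | CC(=O)Oc1cc(OC(C)=O)c(I)c(OC(C)=O)c1 | intermediate
20 | carbon monoxide | [C-]#[O+] | starting material
21 | 2‑{3‑[(2S,3S)‑3‑hydroxy‑2‑(2‑hydroxypropan‑2‑yl)‑7‑(3‑methylbut‑2‑enyl)‑2,3‑dihydro‑1‑benzofuran‑5‑yl]prop‑2‑ynoyl}benzene‑1,3,5‑triyl triacetate | CC(C)=CCc1cc(C#CC(=O)c2c(OC(C)=O)cc(OC(C)=O)cc2OC(C)=O)cc2c1O[C@H](C(C)(C)O)[C@H]2O | intermediate (not isolated)
22 | 4‑{3‑(diethylamino)‑3‑[(2S,3S)‑3‑hydroxy‑2‑(2‑hydroxypropan‑2‑yl)‑7‑(3‑methylbut‑2‑enyl)‑2,3‑dihydro‑1‑benzofuran‑5‑yl]prop‑2‑enoyl}‑5‑hydroxy‑1,3‑phenylene diacetate | CC(C)=CCc1cc(C(=CC(=O)c2c(O)cc(OC(C)=O)cc2OC(C)=O)N(CC)CC)cc2c1O[C@H](C(C)(C)O)[C@H]2O | intermediate (not isolated)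
23 | 2‑[(2S,3S)‑3‑hydroxy‑2‑(2‑hydroxypropan‑2‑yl)‑7‑(3‑methylbut‑2‑enyl)‑2,3‑dihydro‑1‑benzofuran‑5‑yl]‑4‑oxo‑4H‑chromene‑5,7‑diyl diacetate | CC(C)=CCc1cc(-c2cc(=O)c3c(OC(C)=O)cc(OC(C)=O)cc3o2)cc2c1O[C@H](C(C)(C)O)[C@H]2O | intermediate
24 | 5,7‑dihydroxy‑2‑[(2S,3S)‑3‑hydroxy‑2‑(2‑hydroxypropan‑2‑yl)‑7‑(3‑methylbut‑2‑enyl)‑2,3‑dihydro‑1‑benzofuran‑5‑yl]‑4H‑chromen‑4‑one | CC(C)=CCc1cc(-c2cc(=O)c3c(O)cc(O)cc3o2)cc2c1O[C@H](C(C)(C)O)[C@H]2O | target

**Step count**
Total: 14 steps. Longest linear sequence: 12 steps (steps 1–10, 13, 14); steps 11 and 12 form the short branch to 19.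

**Steps most likely to fail**

Step 13 (key step). The aroylpalladium intermediate may be intercepted by diethylamine before the alkyne is transferred, the alkyne may couple without CO insertion, or oxidative addition at the doubly ortho‑substituted iodide may be too slow. The fallback builds the same ynone without CO. It sets out from triol 17 and alkyne 16 and comes back to the route at 23. Triol 17 would be carboxylated (KHCO3, CO2, water, 60 °C) to 2,4,6‑trihydroxybenzoic acid F1, peracetylated (Ac2O, pyridine) to 2,4,6‑triacetoxybenzoic acid F2, and converted with oxalyl chloride and catalytic DMF into 2,4,6‑triacetoxybenzoyl chloride F3. A copper‑cocatalysed acyl Sonogashira coupling of F3 with 16 (PdCl2(PPh3)2, CuI, Et3N, THF, rt) should give ynone 21, now isolated. Diethylamine in THF would then carry out acetate cleavage, amine addition and 6‑endo closure through 22 to give 23.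

Step 5. The cis methyl group on the alkene may lower the rate difference between the enantiomers, and the Lewis‑acidic titanium may ionise the electron‑rich benzylic allylic alcohol. The fallback replaces resolution by asymmetric reduction. It sets out from 7 and returns at 8. Oxidation of 7 with MnO2 in CH2Cl2 would give 1‑[5‑iodo‑3‑(prop‑2‑enyl)‑2‑(triisopropylsilyloxy)phenyl]‑3‑methylbut‑2‑en‑1‑one F4. Corey–Bakshi–Shibata reduction with (S)‑2‑methyl‑CBS‑oxazaborolidine and BH3·SMe2 at low temperature should then give (R)‑8, assuming that the ortho‑silyloxyaryl group acts as the larger ketone substituent.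

Step 6. Facial selectivity of the peracid may be insufficient, the allyl group may be over‑oxidised, or the product epoxide may be opened by acid. The fallback sets the oxirane centre by reagent control and then corrects the carbinol. It sets out from 7 and returns at 9. The titanium D‑tartrate epoxidation of step 5, stopped near half conversion, would be harvested for its epoxide, the erythro compound (R)‑[(2R)‑3,3‑dimethyloxiran‑2‑yl][5‑iodo‑3‑(prop‑2‑enyl)‑2‑(triisopropylsilyloxy)phenyl]methanol F5, which comes from the (S)‑enantiomer. Mitsunobu inversion of its carbinol (4‑nitrobenzoic acid, PPh3, DIAD, toluene, 0 °C) would give (S)‑[(2R)‑3,3‑dimethyloxiran‑2‑yl][5‑iodo‑3‑(prop‑2‑enyl)‑2‑(triisopropylsilyloxy)phenyl]methyl 4‑nitrobenzoate F6. Brief methanolysis (K2CO3, MeOH, 0 °C) should then release threo epoxy alcohol 9.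

**Further compounds**
F1 | step 13 | 2,4,6‑trihydroxybenzoic acid | OC(=O)c1c(O)cc(O)cc1O
F2 | step 13 | 2,4,6‑triacetoxybenzoic acid | CC(=O)Oc1cc(OC(C)=O)c(C(=O)O)c(OC(C)=O)c1
F3 | step 13 | 2,4,6‑triacetoxybenzoyl chloride | CC(=O)Oc1cc(OC(C)=O)c(C(Cl)=O)c(OC(C)=O)c1
F4 | step 5 | 1‑[5‑iodo‑3‑(prop‑2‑enyl)‑2‑(triisopropylsilyloxy)phenyl]‑3‑methylbut‑2‑en‑1‑one | CC(C)=CC(=O)c1cc(I)cc(CC=C)c1O[Si](C(C)C)(C(C)C)C(C)C
F5 | step 6 | (R)‑[(2R)‑3,3‑dimethyloxiran‑2‑yl][5‑iodo‑3‑(prop‑2‑enyl)‑2‑(triisopropylsilyloxy)phenyl]methanol | CC1(C)O[C@@H]1[C@H](O)c2cc(I)cc(CC=C)c2O[Si](C(C)C)(C(C)C)C(C)C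
F6 | step 6 | (S)‑[(2R)‑3,3‑dimethyloxiran‑2‑yl][5‑iodo‑3‑(prop‑2‑enyl)‑2‑(triisopropylsilyloxy)phenyl]methyl 4‑nitrobenzoate | CC1(C)O[C@@H]1[C@@H](OC(=O)c2ccc(cc2)[N+](=O)[O-])c3cc(I)cc(CC=C)c3O[Si](C(C)C)(C(C)C)C(C)C
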